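**Plan**
- Retrosynthesis: the CO2H and 5-OH groups are unmasked last (methyl ester, MOM ether). The chromene C3=C4 bond is made late by dehydrogenation of a chroman, so no other C=C bond is present when the carbocycle is hydrogenated.
- The cyclohexane is cut at C1–C6 and C4–C5 (C1 carries CO2H, C3 is the C(CH3)2 carbon). C1 is a latent malonate carbanion and C4 a latent aldehyde that cannot enolise because C3 is quaternary, so a vinylphosphonium salt can deliver C5–C6 by conjugate addition followed by Wittig ring closure.
- The annulation precursor is cut at C2–C3 (Michael addition of isobutyraldehyde to an alkylidene malonate) and at the alkylidene C=C bond (Knoevenagel). The chroman is cut at C4–C4a (B-alkyl Suzuki coupling) and O1–C8a (Pd C–O coupling), back to (R)-linalool.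
- Forward order: aryl halide → chroman (oxygen ring) → side-chain aldehyde → alkylidene malonate → Michael adduct → cyclohexene → cyclohexane → trans monoester → chromene → target.
- Stereochemistry: chromene C2 is carried unchanged from (R)-linalool; cyclohexane C2 is set by the catalyst-controlled Michael addition; C1 is set by base equilibration of the ester to the trans (diequatorial) isomer.

Key step: step 8

Assumption: in step 7 the enantiomer of the primary amine–thiourea is taken to be the one that sends the enamine to the Re face of the β-carbon of 11.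

**Step 1**
Reactants: 1 3-bromo-5-methylphenol
Product: 2 1-bromo-3-(methoxymethoxy)-5-methylbenzene
Conditions: NaH (1.2 equiv), THF/DMF, 0 °C; MOMCl (1.2 equiv), 0 °C to rt
Reagents that add atoms: chloromethyl methyl ether, COCCl
Why: Williamson-type O-alkylation of the phenoxide; the MOM acetal should withstand every later basic, reductive and oxidative step and is removed by mild acid at the end.

**Step 2**
Reactants: 2 1-bromo-3-(methoxymethoxy)-5-methylbenzene
Product: 4 1-bromo-2-iodo-3-(methoxymethoxy)-5-methylbenzene, via aryllithium 3 (not isolated)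
Conditions: LiN(i-Pr)2 (1.1 equiv), THF, −78 °C; I2 (1.2 equiv), −78 °C to rt
Reagents that add atoms: iodine, II
Why: Directed ortho-metalation: the amide base removes the most acidic ring hydrogen, the one between OMOM and Br, without bromine–lithium exchange, and iodine traps the aryllithium.

**Step 3**
Reactants: 5 (R)-linalool; 4 1-bromo-2-iodo-3-(methoxymethoxy)-5-methylbenzene
Product: 7 (3R)-1-[2-bromo-6-(methoxymethoxy)-4-methylphenyl]-3,7-dimethyloct-6-en-3-ol, via alkylborane 6 (not isolated)
Conditions: 9-BBN (0.5 M in THF, 1.5 equiv), 0 °C to rt; then 4 (1.0 equiv), Pd(dppf)Cl2 (5 mol%), aq. K3PO4 (3 equiv), DMF, 50 °C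
Reagents that add atoms: none
Why: 9-BBN should hydroborate only the monosubstituted vinyl group (anti-Markovnikov), and the B-alkyl Suzuki–Miyaura coupling should take place at C–I in preference to C–Br; the carbinol stereocentre is not touched.

**Step 4**
Reactants: 7 (3R)-1-[2-bromo-6-(methoxymethoxy)-4-methylphenyl]-3,7-dimethyloct-6-en-3-ol
Product: 8 (2R)-5-(methoxymethoxy)-2,7-dimethyl-2-(4-methylpent-3-en-1-yl)chromane
Conditions: Pd(OAc)2 (3 mol%), 2-(di-tert-butylphosphino)-1,1'-binaphthyl (4 mol%), Cs2CO3 (1.5 equiv), toluene, 80 °C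
Reagents that add atoms: none
Why: Buchwald-type intramolecular Pd-catalysed C–O coupling; the tertiary alkoxide has no hydrogen on the carbinol carbon, so β-hydride elimination is excluded, and because the aryl–O bond is the one formed, the configuration at the carbinol carbon is retained.

**Step 5**
Reactants: 8 (2R)-5-(methoxymethoxy)-2,7-dimethyl-2-(4-methylpent-3-en-1-yl)chromane
Product: 9 3-[(2S)-5-(methoxymethoxy)-2,7-dimethylchroman-2-yl]propanal
Conditions: OsO4 (2 mol%), NaIO4 (4 equiv), 2,6-lutidine (2 equiv), dioxane/H2O (3:1), rt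
Reagents that add atoms: osmium tetroxide, O=[Os](=O)(=O)=O (catalytic oxygen carrier); sodium periodate, [Na+].[O-]I(=O)(=O)=O (terminal oxidant)
Why: Johnson–Lemieux oxidation (dihydroxylation, then periodate glycol cleavage) of the only C=C bond; the stereocentre is not involved and only its descriptor changes, by CIP priority.

**Step 6**
Reactants: 9 3-[(2S)-5-(methoxymethoxy)-2,7-dimethylchroman-2-yl]propanal; 10 dimethyl malonate
Product: 11 dimethyl 2-{3-[(2R)-5-(methoxymethoxy)-2,7-dimethylchroman-2-yl]propylidene}malonate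
Conditions: piperidine (0.1 equiv), AcOH (0.1 equiv), benzene, reflux, Dean–Stark trap
Reagents that add atoms: none
Why: Knoevenagel condensation of an aliphatic aldehyde with an active methylene compound under piperidinium acetate catalysis, driven by removal of water.

**Step 7**
Reactants: 11 dimethyl 2-{3-[(2R)-5-(methoxymethoxy)-2,7-dimethylchroman-2-yl]propylidene}malonate; 12 isobutyraldehyde
Product: 13 dimethyl 2-{(3R)-1-[(2R)-5-(methoxymethoxy)-2,7-dimethylchroman-2-yl]-4,4-dimethyl-5-oxopentan-3-yl}malonate
Conditions: 12 (5 equiv), 1-(trans-2-aminocyclohexyl)-3-[3,5-bis(trifluoromethyl)phenyl]thiourea (20 mol%, used as whichever enantiomer delivers the (3R) centre), PhCO2H (20 mol%), toluene, 40 °C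
Reagents that add atoms: none
Why: Enamine-catalysed Michael addition: the primary amine condenses with the α-branched aldehyde, the thiourea binds both ester carbonyl groups of 11, and the enamine carbon adds to the Re face of the β-carbon, which should set the (3R) centre under catalyst control, since the donor carbon is not stereogenic and the chroman centre is remote.

**Step 8**
Reactants: 13 dimethyl 2-{(3R)-1-[(2R)-5-(methoxymethoxy)-2,7-dimethylchroman-2-yl]-4,4-dimethyl-5-oxopentan-3-yl}malonate; 14 vinyltriphenylphosphonium bromide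
Product: 17 dimethyl (6S)-6-{2-[(2R)-5-(methoxymethoxy)-2,7-dimethylchroman-2-yl]ethyl}-5,5-dimethylcyclohex-3-ene-1,1-dicarboxylate, via sodium malonate 15 (not isolated), via phosphorus ylide 16 (not isolated)
Conditions: NaH (1.1 equiv), THF, 0 °C, 30 min; then 14 (1.2 equiv), THF/DMF (4:1), 0 °C to 60 °C
Reagents that add atoms: none
Why: NaH removes the malonate C–H of 13 (the only acidic hydrogen, because the aldehyde sits on the quaternary C(CH3)2 carbon and cannot enolise), and the soft carbanion 15 adds to the β-carbon of the vinylphosphonium salt 14, which forms the first C–C bond and at the same time generates the ylide 16 on the neighbouring carbon. The ylide carbon then attacks the aldehyde in the same molecule, and collapse of the oxaphosphetane expels Ph3P=O and forms the second C–C bond as the ring C=C bond. The closest known reaction type is the Schweizer annulation, in which carbanions of oxo-malonates and vinyltriphenylphosphonium bromide give cyclopentenes and cyclohexenes by conjugate addition followed by intramolecular Wittig olefination. The cyclohexene closes by 6-exo-trig addition of the ylide carbon to the carbonyl group, helped by the gem-dimethyl (Thorpe–Ingold) effect, and a Wittig closure inside a six-membered ring can only give the cis alkene. No stereocentre is created, and the existing one next to the malonate carbon carries no acidic hydrogen and should be kept (the descriptor changes from R to S by CIP priority only). The selectivity needed is capture of the carbanion by 14 before it can revert by retro-Michael loss of the isobutyraldehyde enolate, and Wittig closure within the molecule and not between molecules; full deprotonation before 14 is added, the high electrophilicity of 14 and moderate dilution should secure both.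

**Step 9**
Reactants: 17 dimethyl (6S)-6-{2-[(2R)-5-(methoxymethoxy)-2,7-dimethylchroman-2-yl]ethyl}-5,5-dimethylcyclohex-3-ene-1,1-dicarboxylate
Product: 18 dimethyl (2S)-2-{2-[(2R)-5-(methoxymethoxy)-2,7-dimethylchroman-2-yl]ethyl}-3,3-dimethylcyclohexane-1,1-dicarboxylate
Conditions: H2 (1 atm), 10% Pd/C, EtOAc, rt
Reagents that add atoms: none
Why: Heterogeneous catalytic hydrogenation of the only C=C bond; the aryl ethers, the non-benzylic chroman C2–O bond, the acetal and the esters are inert, and no stereocentre is formed.

**Step 10**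
Reactants: 18 dimethyl (2S)-2-{2-[(2R)-5-(methoxymethoxy)-2,7-dimethylchroman-2-yl]ethyl}-3,3-dimethylcyclohexane-1,1-dicarboxylate
Product: 20 methyl (1S,2R)-2-{2-[(2R)-5-(methoxymethoxy)-2,7-dimethylchroman-2-yl]ethyl}-3,3-dimethylcyclohexane-1-carboxylate, via monoester epimer mixture 19 (not isolated)
Conditions: LiCl (3 equiv), H2O (2 equiv), DMSO, 150 °C; then NaOMe (1 equiv), MeOH, 65 °C
Reagents that add atoms: none
Why: Krapcho dealkoxycarbonylation gives both C1 epimers 19, and NaOMe then equilibrates the ester through its enolate towards the trans isomer with both ring substituents equatorial, which should set the (1S) centre under thermodynamic control from the fixed (2R) centre (the minor cis epimer is separated and resubmitted).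

**Step 11**
Reactants: 20 methyl (1S,2R)-2-{2-[(2R)-5-(methoxymethoxy)-2,7-dimethylchroman-2-yl]ethyl}-3,3-dimethylcyclohexane-1-carboxylate
Product: 21 methyl (1S,2R)-2-{2-[(2R)-5-(methoxymethoxy)-2,7-dimethyl-2H-chromen-2-yl]ethyl}-3,3-dimethylcyclohexane-1-carboxylate
Conditions: DDQ (1.5 equiv), benzene, 80 °C
Reagents that add atoms: none
Why: DDQ dehydrogenation of a chroman to a 2H-chromene: hydride abstraction from the benzylic C4–H, whose cation is stabilised by the two ortho oxygen atoms, followed by loss of a C3 proton; C2 is quaternary and should be neither oxidised nor epimerised.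

**Step 12**
Reactants: 21 methyl (1S,2R)-2-{2-[(2R)-5-(methoxymethoxy)-2,7-dimethyl-2H-chromen-2-yl]ethyl}-3,3-dimethylcyclohexane-1-carboxylate
Product: 23 (1S,2R)-2-{2-[(2R)-5-hydroxy-2,7-dimethyl-2H-chromen-2-yl]ethyl}-3,3-dimethylcyclohexane-1-carboxylic acid, via lithium carboxylate 22 (not isolated)
Conditions: LiOH (5 equiv), THF/H2O (3:1), 50 °C; then 3 M aq. HCl to pH 1, 40 °C
Reagents that add atoms: lithium hydroxide, [Li+].[OH-]
Why: Saponification of the methyl ester and then acid hydrolysis of the MOM acetal in the same flask; the trans acid is the thermodynamic epimer, and both operations stay at or below 50 °C so that the 2H-chromene should not epimerise at C2 by thermal electrocyclic ring opening.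

**Compound list**
1 | 3-bromo-5-methylphenol | Cc1cc(O)cc(Br)c1 | starting material
2 | 1-bromo-3-(methoxymethoxy)-5-methylbenzene | COCOc1cc(C)cc(Br)c1 | intermediate
3 | [2-bromo-6-(methoxymethoxy)-4-methylphenyl]lithium | [Li]c1c(Br)cc(C)cc1OCOC | intermediate (not isolated)
4 | 1-bromo-2-iodo-3-(methoxymethoxy)-5-methylbenzene | COCOc1cc(C)cc(Br)c1I | intermediate
5 | (R)-linalool, (3R)-3,7-dimethylocta-1,6-dien-3-ol | C=C[C@](C)(O)CCC=C(C)C | starting material
6 | (3S)-1-(9-borabicyclo[3.3.1]nonan-9-yl)-3,7-dimethyloct-6-en-3-ol | C(CB1C2CCCC1CCC2)[C@](C)(O)CCC=C(C)C | intermediate (not isolated)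
7 | (3R)-1-[2-bromo-6-(methoxymethoxy)-4-methylphenyl]-3,7-dimethyloct-6-en-3-ol | C(Cc1c(Br)cc(C)cc1OCOC)[C@](C)(O)CCC=C(C)C | intermediate
8 | (2R)-5-(methoxymethoxy)-2,7-dimethyl-2-(4-methylpent-3-en-1-yl)chromane | COCOc1cc(C)cc2c1CC[C@@](C)(CCC=C(C)C)O2 | intermediate
9 | 3-[(2S)-5-(methoxymethoxy)-2,7-dimethylchroman-2-yl]propanal | COCOc1cc(C)cc2c1CC[C@@](C)(CCC=O)O2 | intermediate
10 | dimethyl malonate | COC(=O)CC(=O)OC | starting material
11 | dimethyl 2-{3-[(2R)-5-(methoxymethoxy)-2,7-dimethylchroman-2-yl]propylidene}malonate | COCOc1cc(C)cc2c1CC[C@@](C)(CCC=C(C(=O)OC)C(=O)OC)O2 | intermediate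
12 | isobutyraldehyde (2-methylpropanal) | CC(C)C=O | starting material
13 | dimethyl 2-{(3R)-1-[(2R)-5-(methoxymethoxy)-2,7-dimethylchroman-2-yl]-4,4-dimethyl-5-oxopentan-3-yl}malonate | COCOc1cc(C)cc2c1CC[C@@](C)(CC[C@H](C(C(=O)OC)C(=O)OC)C(C)(C)C=O)O2 | intermediate
14 | vinyltriphenylphosphonium bromide | C=C[P+](c1ccccc1)(c1ccccc1)c1ccccc1.[Br-] | starting material
15 | sodium salt of the malonate carbanion of 13 | COCOc1cc(C)cc2c1CC[C@@](C)(CC[C@H]([C-](C(=O)OC)C(=O)OC)C(C)(C)C=O)O2.[Na+] | intermediate (not isolated)
16 | phosphorus ylide: 13 carrying CH2–CH=PPh3 on the malonate carbon | COCOc1cc(C)cc2c1CC[C@@](C)(CC[C@H](C(CC=P(c3ccccc3)(c3ccccc3)c3ccccc3)(C(=O)OC)C(=O)OC)C(C)(C)C=O)O2 | intermediate (not isolated)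
17 | dimethyl (6S)-6-{2-[(2R)-5-(methoxymethoxy)-2,7-dimethylchroman-2-yl]ethyl}-5,5-dimethylcyclohex-3-ene-1,1-dicarboxylate | COCOc1cc(C)cc2c1CC[C@@](C)(CC[C@@H]1C(C(=O)OC)(C(=O)OC)CC=CC1(C)C)O2 | intermediate
18 | dimethyl (2S)-2-{2-[(2R)-5-(methoxymethoxy)-2,7-dimethylchroman-2-yl]ethyl}-3,3-dimethylcyclohexane-1,1-dicarboxylate | COCOc1cc(C)cc2c1CC[C@@](C)(CC[C@@H]1C(C(=O)OC)(C(=O)OC)CCCC1(C)C)O2 | intermediate
19 | methyl (2R)-2-{2-[(2R)-5-(methoxymethoxy)-2,7-dimethylchroman-2-yl]ethyl}-3,3-dimethylcyclohexane-1-carboxylate, both C1 epimers | COCOc1cc(C)cc2c1CC[C@@](C)(CC[C@@H]1C(C(=O)OC)CCCC1(C)C)O2 | intermediate (not isolated)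
20 | methyl (1S,2R)-2-{2-[(2R)-5-(methoxymethoxy)-2,7-dimethylchroman-2-yl]ethyl}-3,3-dimethylcyclohexane-1-carboxylate (trans) | COCOc1cc(C)cc2c1CC[C@@](C)(CC[C@@H]1[C@@H](C(=O)OC)CCCC1(C)C)O2 | intermediate
21 | methyl (1S,2R)-2-{2-[(2R)-5-(methoxymethoxy)-2,7-dimethyl-2H-chromen-2-yl]ethyl}-3,3-dimethylcyclohexane-1-carboxylate | COCOc1cc(C)cc2c1C=C[C@@](C)(CC[C@@H]1[C@@H](C(=O)OC)CCCC1(C)C)O2 | intermediate
22 | lithium (1S,2R)-2-{2-[(2R)-5-(methoxymethoxy)-2,7-dimethyl-2H-chromen-2-yl]ethyl}-3,3-dimethylcyclohexane-1-carboxylate | COCOc1cc(C)cc2c1C=C[C@@](C)(CC[C@@H]1[C@@H](C(=O)[O-])CCCC1(C)C)O2.[Li+] | intermediate (not isolated)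
23 | (1S,2R)-2-{2-[(2R)-5-hydroxy-2,7-dimethyl-2H-chromen-2-yl]ethyl}-3,3-dimethylcyclohexane-1-carboxylic acid | Cc1cc(O)c2c(c1)O[C@](C)(CC[C@@H]1[C@@H](C(=O)O)CCCC1(C)C)C=C2 | target

**Step count**
Total: 12 steps. Longest linear sequence: 12 steps (1 to 23); (R)-linalool 5 enters at step 3.

**Steps most likely to fail**

Step 7. The process at risk is slow addition of the hindered enamine to a weakly electrophilic β-alkyl alkylidene malonate, with poor facial discrimination and deconjugation of 11 to its β,γ-isomer. The fallback replaces enamine catalysis by a stoichiometric chiral azaenolate (Enders hydrazone Michael addition). It sets out from 12 and 11 and comes back at 13. Isobutyraldehyde 12 is condensed with 1-amino-2-(methoxymethyl)pyrrolidine of the hand that leads to 13 (SAMP or RAMP) to give the hydrazone of isobutyraldehyde F1. F1 is deprotonated with LiN(i-Pr)2 in THF (0 °C, then −78 °C) and the azaenolate is added to 11 at −78 °C to give the hydrazone of the Michael adduct F2. Cleavage of the hydrazone with aqueous oxalic acid (or CuCl2) in ether gives aldehyde 13.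

Step 8. The process at risk is retro-Michael fragmentation of the malonate anion before it is captured, and quenching of the ylide by proton transfer instead of ring closure. The fallback forms the same two bonds one after the other, by allylation, methylenation and ring-closing metathesis. It sets out from 13 and comes back at 17. Allylation of the malonate C–H with allyl methyl carbonate and Pd(PPh3)4 in THF, without added base so that the carbanion stays at low concentration, gives the allylated malonate aldehyde F3. Wittig methylenation of the aldehyde with Ph3P=CH2 (THF, −78 °C to 0 °C) gives the diene F4. Ring-closing metathesis with the second-generation Grubbs catalyst (CH2Cl2, 40 °C) gives cyclohexene 17.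

Step 11. The process at risk is sluggish or unselective hydride abstraction, trapping of the benzylic cation by the hydroquinone, and acid-induced loss of the MOM group. The fallback functionalises C4 of the chroman stepwise instead of dehydrogenating it directly. It sets out from 20 and comes back at 21. Benzylic oxidation at C4 (t-BuOOH, catalytic CrO3, CH2Cl2, rt) gives the chroman-4-one F5. Reduction with NaBH4 (MeOH, 0 °C) gives the chroman-4-ol F6 as either C4 epimer. Dehydration with catalytic p-TsOH in benzene at 50 °C gives chromene 21.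

**Further compounds**
F1 | step 7 | (E)-2-(methoxymethyl)-N-(2-methylpropylidene)pyrrolidin-1-amine (one enantiomer; the SMILES of F1 and F2 omit the configuration of the auxiliary) | CC(C)/C=N/N1CCCC1COC
F2 | step 7 | SAMP or RAMP hydrazone of aldehyde 13 | COCOc1cc(C)cc2c1CC[C@@](C)(CC[C@H](C(C(=O)OC)C(=O)OC)C(C)(C)/C=N/N1CCCC1COC)O2
F3 | step 8 | dimethyl 2-allyl-2-{(3S)-1-[(2R)-5-(methoxymethoxy)-2,7-dimethylchroman-2-yl]-4,4-dimethyl-5-oxopentan-3-yl}malonate | COCOc1cc(C)cc2c1CC[C@@](C)(CC[C@H](C(CC=C)(C(=O)OC)C(=O)OC)C(C)(C)C=O)O2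
F4 | step 8 | dimethyl 2-allyl-2-{(3S)-1-[(2R)-5-(methoxymethoxy)-2,7-dimethylchroman-2-yl]-4,4-dimethylhex-5-en-3-yl}malonate | COCOc1cc(C)cc2c1CC[C@@](C)(CC[C@H](C(CC=C)(C(=O)OC)C(=O)OC)C(C)(C)C=C)O2
F5 | step 11 | methyl (1S,2R)-2-{2-[(2R)-5-(methoxymethoxy)-2,7-dimethyl-4-oxochroman-2-yl]ethyl}-3,3-dimethylcyclohexane-1-carboxylate | COCOc1cc(C)cc2c1C(=O)C[C@@](C)(CC[C@@H]1[C@@H](C(=O)OC)CCCC1(C)C)O2
F6 | step 11 | methyl (1S,2R)-2-{2-[(2R)-4-hydroxy-5-(methoxymethoxy)-2,7-dimethylchroman-2-yl]ethyl}-3,3-dimethylcyclohexane-1-carboxylate, either C4 epimer | COCOc1cc(C)cc2c1C(O)C[C@@](C)(CC[C@@H]1[C@@H](C(=O)OC)CCCC1(C)C)O2
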